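**Retrosynthetic overview**
- Endgame: the enal comes from a silyl-protected allylic alcohol (desilylation, MnO2); the angelate from the (R)-carbinol; the carbinol from the aryl methyl ketone by asymmetric transfer hydrogenation.
- Key disconnection: the O1–C2 bond of the dihydrofuran ring, formed when the phenoxide attacks C2 as the terminus of a π-allylpalladium complex derived from a trans aryl vinyl epoxide; in the same operation the acetyl group moves from O1 to the C3 oxygen.
- The epoxide (C2–C3 bond and both ring stereocentres) is made in the same flask from 4-acetyl-2-formylphenyl acetate and a chiral allylic sulfonium ylide based on isothiocineole.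
- Enabling feature: C2 carries the 1,1-disubstituted C=CH2 carbon, so O1–C2 is an allyl aryl ether. The C3 oxygen is vicinal to C2 (epoxide retron) and reaches the O1 acetyl through C3–C3a–C7a (six-membered acyl-transfer path). Net retention at C2 turns a trans epoxide into the cis-2,3 ring.
- Ring order: benzene ring bought (4'-hydroxyacetophenone); oxirane (temporary ring), then the dihydrofuran ring (O1, C2, C3, C3a, C7a), both in step 7.

Key step: step 7

Assumption: the ylide from (1S,4S,5S)-isothiocineole is taken to give the (2S,3S)-epoxide (exo S-alkylation, aldehyde attack on the ylide face remote from the gem-dimethyl carbon); if the sense proves opposite, the (1R,4R,5R) sulfide is used instead and every other operation stays the same.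

Step 1
Reactants: 1 4'-hydroxyacetophenone
Product: 2 5-acetyl-2-hydroxybenzaldehyde
Conditions: hexamethylenetetramine, CF3CO2H, 85 °C; then H2O, 60 °C
Reagents that add atoms: hexamethylenetetramine, C1N2CN3CN1CN(C2)C3; water, O
Why: Duff ortho-formylation, in which the iminium electrophile released from hexamethylenetetramine attacks the only activated free position (ortho to the hydroxyl, para being blocked), hydride transfer and hydrolysis then unveil the aldehyde, and the acetyl and new formyl groups deactivate the ring against a second formylation.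

Step 2
Reactants: 2 5-acetyl-2-hydroxybenzaldehyde
Product: 3 4-acetyl-2-formylphenyl acetate
Conditions: Ac2O, Et3N, DMAP (cat.), CH2Cl2, 0 °C
Reagents that add atoms: acetic anhydride, CC(=O)OC(C)=O
Why: Base-mediated O-acetylation (nucleophilic catalysis) of the acidic phenol; without acid the aldehyde is not converted into an acylal, and the aryl acetate both masks the phenol and stores the acetyl group needed later at C3.

Step 3
Reactants: 4 2-methylenepropane-1,3-diol
Product: 5 2-({[tert-butyl(diphenyl)silyl]oxy}methyl)prop-2-en-1-ol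
Conditions: NaH (1.0 equiv), THF, 0 °C to rt; then t-BuPh2SiCl
Reagents that add atoms: tert-butyl(chloro)diphenylsilane, CC(C)(C)[Si](Cl)(c1ccccc1)c1ccccc1
Why: Monosilylation of a symmetric diol through its monosodium alkoxide (O-silylation), which should react once because one equivalent of NaH leaves the second hydroxyl undeprotonated.

Step 4
Reactants: 5 2-({[tert-butyl(diphenyl)silyl]oxy}methyl)prop-2-en-1-ol
Product: 6 {[2-(bromomethyl)prop-2-en-1-yl]oxy}(tert-butyl)diphenylsilane
Conditions: CBr4, PPh3, CH2Cl2, 0 °C
Reagents that add atoms: carbon tetrabromide, BrC(Br)(Br)Br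
Why: Appel bromination of the primary allylic alcohol under neutral conditions; direct and allylic (SN2') substitution lead to the same bromide.

Step 5
Reactants: 7 (S)-(−)-limonene
Product: 8 (1S,4S,5S)-4,7,7-trimethyl-6-thiabicyclo[3.2.1]octane (isothiocineole)
Conditions: S8, γ-terpinene, neat, 125 °C; distillation
Reagents that add atoms: sulfur, S1SSSSSSS1
Why: Known one-step radical sulfuration of limonene (thiyl-radical cyclisation across both alkenes with hydrogen-atom transfer from γ-terpinene), in which C1 keeps the configuration of (S)-limonene, the bridge fixes C5, and hydrogen delivery to the C4 radical sets the methyl-bearing centre.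

Step 6
Reactants: 6 {[2-(bromomethyl)prop-2-en-1-yl]oxy}(tert-butyl)diphenylsilane; 8 (1S,4S,5S)-isothiocineole
Product: 9 (1S,4S,5S)-6-[2-({[tert-butyl(diphenyl)silyl]oxy}methyl)prop-2-en-1-yl]-4,7,7-trimethyl-6-thiabicyclo[3.2.1]octan-6-ium trifluoromethanesulfonate (S-allyl group exo)
Conditions: LiOSO2CF3, CH2Cl2/H2O, rt
Reagents that add atoms: lithium trifluoromethanesulfonate, [Li+].[O-]S(=O)(=O)C(F)(F)F
Why: SN2 S-alkylation of the sulfide by the allylic bromide with exchange to the non-nucleophilic triflate (which prevents dealkylation by bromide); alkylation on the less hindered exo lone pair of sulfur should give a single sulfonium diastereomer.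

Step 7
Reactants: 3 4-acetyl-2-formylphenyl acetate; 9 sulfonium triflate
Product: 12 (2S,3S)-5-acetyl-2-(3-{[tert-butyl(diphenyl)silyl]oxy}prop-1-en-2-yl)-2,3-dihydro-1-benzofuran-3-yl acetate (2,3-cis), via sulfonium ylide 10 (not isolated), via trans-vinyl epoxide 11 (not isolated)
Conditions: 9 (1.0 equiv), 3 (1.1 equiv), phosphazene base P2-Et (1.0 equiv), CH2Cl2, −78 to −20 °C; then Pd(PPh3)4 (5 mol %), THF, 0 °C
Reagents that add atoms: none
Why: Proposed new method: ylide 10 adds to the aldehyde of 3 and the anti betaine closes to trans-epoxide 11 (3-exo-tet), after which zerovalent palladium ionises the allylic C2–O bond with inversion, the released C3 alkoxide takes the acetyl group from the phenol oxygen through a six-membered tetrahedral intermediate, and the phenoxide so unmasked attacks C2 of the π-allyl complex anti to the metal, closing the dihydrofuran ring by the O1–C2 bond (5-exo attack on the allyl terminus). The closest known reactions are chiral-sulfide-mediated Corey–Chaykovsky epoxidation with semistabilised allylic ylides, palladium-catalysed opening of vinyl epoxides by tethered oxygen nucleophiles with net retention (Tsuji–Trost manifold), and O-to-O acyl migration; what is new is their coupling, in which the acyl shift both unmasks the nucleophile and installs the C3 acetate. C3 and C2 are set together in the betaine-forming step by the chiral sulfide (one ylide face shielded) and the anti-betaine preference of semistabilised ylides, and the two inversions at C2 translate the trans epoxide into the 2,3-cis ring, which direct invertive closure of the same epoxide cannot give. The step needs cis over trans, five- over seven-membered closure, and acyl transfer over epoxide re-closure or β-hydride loss; these rest on closure through the short tether outrunning π–σ–π face exchange of the 2-substituted allyl unit, on attack at the internal allyl carbon, and on the 4-acetylphenoxide being by far the better leaving group in the tetrahedral intermediate. Should acyl transfer already occur in the betaine, the phenoxide displaces the sulfonium group directly with inversion (5-exo-tet) and the same cis product results, so both timings converge on 12.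

Step 8
Reactants: 12 (2S,3S)-5-acetyl-2-(3-{[tert-butyl(diphenyl)silyl]oxy}prop-1-en-2-yl)-2,3-dihydro-1-benzofuran-3-yl acetate
Product: 13 (2S,3S)-2-(3-{[tert-butyl(diphenyl)silyl]oxy}prop-1-en-2-yl)-5-[(1R)-1-hydroxyethyl]-2,3-dihydro-1-benzofuran-3-yl acetate
Conditions: RuCl(p-cymene)[(R,R)-TsDPEN] (1 mol %), HCO2H/Et3N (5:2), EtOAc, 30 °C
Reagents that add atoms: none
Why: Noyori–Ikariya asymmetric transfer hydrogenation, an outer-sphere hydride transfer to the aryl methyl ketone under catalyst control (the (R,R)-ligand should give the (R)-carbinol as with acetophenone, the ring stereocentres being too remote to interfere), which leaves alkene, allyl aryl ether, acetate and silyl ether unreduced.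

Step 9
Reactants: 13 (R)-carbinol; 14 angelic acid [(2Z)-2-methylbut-2-enoic acid]
Product: 16 (1R)-1-[(2S,3S)-3-acetoxy-2-(3-{[tert-butyl(diphenyl)silyl]oxy}prop-1-en-2-yl)-2,3-dihydro-1-benzofuran-5-yl]ethyl (2Z)-2-methylbut-2-enoate, via mixed anhydride 15 (not isolated)
Conditions: 14, 2,4,6-Cl3C6H2COCl, Et3N, toluene, rt; then 13, toluene, 60 °C (no DMAP)
Reagents that add atoms: none
Why: Yamaguchi esterification through the mixed anhydride, run without DMAP and at moderate temperature because nucleophilic catalysts and prolonged heating isomerise angelates to tiglates; acylation at oxygen leaves the (R)-carbinol centre untouched.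

Step 10
Reactants: 16 silyl-protected angelate
Product: 17 (1R)-1-[(2S,3S)-3-acetoxy-2-(3-hydroxyprop-1-en-2-yl)-2,3-dihydro-1-benzofuran-5-yl]ethyl (2Z)-2-methylbut-2-enoate
Conditions: Bu4NF, AcOH (1:1), THF, 0 °C to rt
Reagents that add atoms: none
Why: Fluoride-induced cleavage of the primary silyl ether, buffered with acetic acid so that neither acetyl migration nor base-induced loss of acetic acid across C2–C3 (aromatisation to the benzofuran) should occur.

Step 11
Reactants: 17 allylic alcohol
Product: 18 (1R)-1-[(2S,3S)-3-acetoxy-2-(3-oxoprop-1-en-2-yl)-2,3-dihydro-1-benzofuran-5-yl]ethyl (2Z)-2-methylbut-2-enoate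
Conditions: MnO2 (activated, excess), CH2Cl2, rt
Reagents that add atoms: none
Why: Heterogeneous MnO2 oxidation of the only free (primary allylic) alcohol to the 2-substituted acrolein under neutral conditions, so the aldehyde cannot over-oxidise and the acid- and base-sensitive benzylic esters are not stressed.

**Compound list**
1 | 4'-hydroxyacetophenone | CC(=O)c1ccc(O)cc1 | starting material
2 | 5-acetyl-2-hydroxybenzaldehyde | CC(=O)c1ccc(O)c(C=O)c1 | intermediate
3 | 4-acetyl-2-formylphenyl acetate | CC(=O)Oc1ccc(C(C)=O)cc1C=O | intermediate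
4 | 2-methylenepropane-1,3-diol | C=C(CO)CO | starting material
5 | 2-({[tert-butyl(diphenyl)silyl]oxy}methyl)prop-2-en-1-ol | C=C(CO)CO[Si](c1ccccc1)(c1ccccc1)C(C)(C)C | intermediate
6 | {[2-(bromomethyl)prop-2-en-1-yl]oxy}(tert-butyl)diphenylsilane | C=C(CBr)CO[Si](c1ccccc1)(c1ccccc1)C(C)(C)C | intermediate
7 | (S)-(−)-limonene | CC1=CC[C@H](CC1)C(C)=C | starting material
8 | (1S,4S,5S)-4,7,7-trimethyl-6-thiabicyclo[3.2.1]octane (isothiocineole) | C[C@H]1CC[C@H]2C[C@@H]1SC2(C)C | intermediate
9 | (1S,4S,5S)-6-[2-({[tert-butyl(diphenyl)silyl]oxy}methyl)prop-2-en-1-yl]-4,7,7-trimethyl-6-thiabicyclo[3.2.1]octan-6-ium trifluoromethanesulfonate (S-allyl exo) | C[C@H]1CC[C@H]2C[C@@H]1[S@+](CC(=C)CO[Si](c1ccccc1)(c1ccccc1)C(C)(C)C)C2(C)C.[O-]S(=O)(=O)C(F)(F)F | intermediate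
10 | sulfonium ylide of 9 (carbanion on the S-bound allylic CH) | C[C@H]1CC[C@H]2C[C@@H]1[S@+]([CH-]C(=C)CO[Si](c1ccccc1)(c1ccccc1)C(C)(C)C)C2(C)C | intermediate
11 | 4-acetyl-2-[(2S,3S)-3-(3-{[tert-butyl(diphenyl)silyl]oxy}prop-1-en-2-yl)oxiran-2-yl]phenyl acetate (trans) | CC(=O)Oc1ccc(C(C)=O)cc1[C@@H]2O[C@H]2C(=C)CO[Si](c3ccccc3)(c3ccccc3)C(C)(C)C | intermediate
12 | (2S,3S)-5-acetyl-2-(3-{[tert-butyl(diphenyl)silyl]oxy}prop-1-en-2-yl)-2,3-dihydro-1-benzofuran-3-yl acetate | C=C(CO[Si](c3ccccc3)(c3ccccc3)C(C)(C)C)[C@@H]1Oc2ccc(C(C)=O)cc2[C@@H]1OC(C)=O | intermediate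
13 | (2S,3S)-2-(3-{[tert-butyl(diphenyl)silyl]oxy}prop-1-en-2-yl)-5-[(1R)-1-hydroxyethyl]-2,3-dihydro-1-benzofuran-3-yl acetate | C=C(CO[Si](c3ccccc3)(c3ccccc3)C(C)(C)C)[C@@H]1Oc2ccc([C@@H](C)O)cc2[C@@H]1OC(C)=O | intermediate
14 | angelic acid, (2Z)-2-methylbut-2-enoic acid | C/C=C(/C)C(=O)O | starting material
15 | (2Z)-2-methylbut-2-enoic 2,4,6-trichlorobenzoic anhydride | C/C=C(/C)C(=O)OC(=O)c1c(Cl)cc(Cl)cc1Cl | intermediate
16 | (1R)-1-[(2S,3S)-3-acetoxy-2-(3-{[tert-butyl(diphenyl)silyl]oxy}prop-1-en-2-yl)-2,3-dihydro-1-benzofuran-5-yl]ethyl (2Z)-2-methylbut-2-enoate | C=C(CO[Si](c3ccccc3)(c3ccccc3)C(C)(C)C)[C@@H]1Oc2ccc([C@@H](C)OC(=O)/C(C)=C\C)cc2[C@@H]1OC(C)=O | intermediate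
17 | (1R)-1-[(2S,3S)-3-acetoxy-2-(3-hydroxyprop-1-en-2-yl)-2,3-dihydro-1-benzofuran-5-yl]ethyl (2Z)-2-methylbut-2-enoate | C=C(CO)[C@@H]1Oc2ccc([C@@H](C)OC(=O)/C(C)=C\C)cc2[C@@H]1OC(C)=O | intermediate
18 | (1R)-1-[(2S,3S)-3-acetoxy-2-(3-oxoprop-1-en-2-yl)-2,3-dihydro-1-benzofuran-5-yl]ethyl (2Z)-2-methylbut-2-enoate | C=C(C=O)[C@@H]1Oc2ccc([C@@H](C)OC(=O)/C(C)=C\C)cc2[C@@H]1OC(C)=O | target

**Step count**
Total step count: 11. Longest linear sequence: 8 steps (4 → 5 → 6 → 9 → 12 → 13 → 16 → 17 → 18).

**Steps most likely to fail**

1. Step 7 (proposed new method). The retentive course may erode through π–σ–π face exchange of the allyl complex or through re-ionisation of the product allyl aryl ether, with drift towards the trans ring. The aryl acetate may also be cleaved under the basic ylide conditions, or acyl transfer may lag behind β-hydride loss from the alkoxide. The fallback uses known chemistry with invertive instead of retentive logic; it sets out from 2 and returns at 12. The phenol of 2 is silylated (t-BuMe2SiCl, imidazole, DMF) to 5-acetyl-2-{[tert-butyl(dimethyl)silyl]oxy}benzaldehyde F1. The antipodal sulfide (1R,4R,5R)-isothiocineole F2 (purchased, or made as in step 5 from (R)-limonene) is alkylated with 6 as in step 6 to the enantiomeric sulfonium triflate F3. Ylide epoxidation of F1 with F3 (P2-Et, CH2Cl2, −78 °C) should give the (2R,3R)-trans-epoxide F4. Bu4NF in THF then frees the phenoxide, which opens the epoxide at the allylic carbon C2 with inversion (the established anti course for 2-oxiranylphenols) to the (2S,3R)-trans-alcohol F5. A Mitsunobu reaction with acetic acid (PPh3, diisopropyl azodicarboxylate, toluene, 0 °C) inverts C3 and delivers 12.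

2. Step 9. The angeloyl unit may isomerise from Z to E during acylation, and heating with base may cause loss of acetic acid across C2–C3. The fallback builds the Z-alkene on the molecule; it sets out from 13 and returns at 16. Compound 13 is esterified with 2-[bis(2,2,2-trifluoroethoxy)phosphoryl]propanoic acid (carbodiimide, DMAP cat., CH2Cl2, 0 °C) to the phosphonate ester F6. Its potassium salt (KN(SiMe3)2, 18-crown-6, THF, −78 °C) is then combined with acetaldehyde in a Still–Gennari olefination, which should form the (Z)-2-methylbut-2-enoate kinetically at low temperature and give 16.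

3. Step 8. Hydride transfer to the electron-rich ketone may be slow, and the formic acid medium may promote solvolysis of the benzylic acetate or the silyl ether. The fallback sets out from 12 and returns directly at 13. It replaces metal-hydride transfer in acidic formate by boron-based, Lewis-acid-organised hydride delivery in a neutral aprotic medium: Corey–Bakshi–Shibata reduction with (S)-2-methyl-CBS-oxazaborolidine and catecholborane in toluene at −78 °C, which should give the same (R)-carbinol without touching the alkene. No new compound is formed.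

**Further compounds**
F1 | step 7 | 5-acetyl-2-{[tert-butyl(dimethyl)silyl]oxy}benzaldehyde | CC(=O)c1ccc(O[Si](C)(C)C(C)(C)C)c(C=O)c1
F2 | step 7 | (1R,4R,5R)-4,7,7-trimethyl-6-thiabicyclo[3.2.1]octane | C[C@@H]1CC[C@@H]2C[C@H]1SC2(C)C
F3 | step 7 | (1R,4R,5R)-6-[2-({[tert-butyl(diphenyl)silyl]oxy}methyl)prop-2-en-1-yl]-4,7,7-trimethyl-6-thiabicyclo[3.2.1]octan-6-ium trifluoromethanesulfonate (S-allyl exo) | C[C@@H]1CC[C@@H]2C[C@H]1[S@@+](CC(=C)CO[Si](c1ccccc1)(c1ccccc1)C(C)(C)C)C2(C)C.[O-]S(=O)(=O)C(F)(F)F
F4 | step 7 | 1-[4-{[tert-butyl(dimethyl)silyl]oxy}-3-[(2R,3R)-3-(3-{[tert-butyl(diphenyl)silyl]oxy}prop-1-en-2-yl)oxiran-2-yl]phenyl]ethan-1-one (trans) | CC(=O)c1ccc(O[Si](C)(C)C(C)(C)C)c(c1)[C@H]2O[C@@H]2C(=C)CO[Si](c3ccccc3)(c3ccccc3)C(C)(C)C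
F5 | step 7 | 1-[(2S,3R)-2-(3-{[tert-butyl(diphenyl)silyl]oxy}prop-1-en-2-yl)-3-hydroxy-2,3-dihydro-1-benzofuran-5-yl]ethan-1-one (2,3-trans) | C=C(CO[Si](c3ccccc3)(c3ccccc3)C(C)(C)C)[C@@H]1Oc2ccc(C(C)=O)cc2[C@H]1O
F6 | step 9 | (1R)-1-[(2S,3S)-3-acetoxy-2-(3-{[tert-butyl(diphenyl)silyl]oxy}prop-1-en-2-yl)-2,3-dihydro-1-benzofuran-5-yl]ethyl 2-[bis(2,2,2-trifluoroethoxy)phosphoryl]propanoate (both epimers at the phosphonate-bearing carbon) | C=C(CO[Si](c3ccccc3)(c3ccccc3)C(C)(C)C)[C@@H]1Oc2ccc([C@@H](C)OC(=O)C(C)P(=O)(OCC(F)(F)F)OCC(F)(F)F)cc2[C@@H]1OC(C)=O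
F0 | step 8 | none | none
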